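**Retrosynthetic overview**
- The strategy rests on ring A (C1–C5 and C10, labdane numbering): the C1 acetoxy oxygen and the ester carbon C19 on C4 lie cis-1,4 across this ring, so they are treated as the two ends of an O–C(=O) bridge from C1 to C4.
- Key disconnection: the bridged ring A (a 2-oxabicyclo[2.2.2]octenone) is cut at C4–C5 and C1–C10 into 3-methyl-2-pyrone (C1–C4, C18, C19) and an (E)-2-methyl-2-enal (C5–C10, C17, C20).
- Ring order: ring A first (step 5, four stereocentres), ring B second by 6-exo vinyl-radical closure of C8–C9 after the bridge has been opened to the C1 acetate and the C19 methyl ester.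
- Side chain: the formyl carbon C9 is homologated to C11/C12 before ring B closes; C12 is then taken to the aldehyde and two Wittig reactions build C12=C13 (E) and C14=C15.
- Precursors: the pyrone by methyl cross-coupling of 3-bromo-2-pyrone; the enal from tert-butyl acetate, 2,3-dibromopropene and a formyl ylide.

Key step: step 5

Remark: positions are given in labdane numbering (ring A = C1–C5, C10; ring B = C5–C10; C18/C19 on C4, C20 on C10, C17 on C8); in this numbering the target is (1S,4R,5S,9R,10S,12E), an ent-labdane. 3-Bromo-2H-pyran-2-one is taken as the purchasable pyrone.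

**Step 1**
Reactants: 1 3-bromo-2H-pyran-2-one
Product: 2 3-methyl-2H-pyran-2-one
Conditions: MeZnCl (1.5 equiv), Pd(PPh3)4 (5 mol %), THF, 0 °C → rt
Reagents that add atoms: methylzinc chloride, C[Zn]Cl
Why: Negishi cross-coupling at the C3–Br bond, which should undergo oxidative addition readily, under neutral conditions that spare the base-sensitive pyrone.

**Step 2**
Reactants: 3 tert-butyl acetate; 4 2,3-dibromoprop-1-ene
Product: 6 tert-butyl 4-bromopent-4-enoate, via lithium enolate 5 (not isolated)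
Conditions: LiN(iPr)2 (1.05 equiv), THF, −78 °C; then 4, −78 → 0 °C
Reagents that add atoms: none
Why: SN2 alkylation of a lithium ester enolate at the allylic bromide, with the vinylic bromide inert and the tert-butyl ester suppressing Claisen self-condensation.

**Step 3**
Reactants: 6 tert-butyl 4-bromopent-4-enoate
Product: 8 4-bromopent-4-enal, via aluminium hemiacetal 7 (not isolated)
Conditions: iBu2AlH (1.1 equiv), CH2Cl2, −78 °C; MeOH, then aq. KNaC4H4O6
Reagents that add atoms: none
Why: partial ester reduction that should stop at the tetrahedral aluminium hemiacetal at −78 °C and release the aldehyde only on work-up.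

**Step 4**
Reactants: 8 4-bromopent-4-enal; 9 2-(triphenylphosphoranylidene)propanal
Product: 10 (2E)-6-bromo-2-methylhepta-2,6-dienal
Conditions: CH2Cl2, 40 °C
Reagents that add atoms: none
Why: Wittig olefination with a stabilised ylide, which should give the (E)-trisubstituted enal.

**Step 5**
Reactants: 2 3-methyl-2H-pyran-2-one; 10 (2E)-6-bromo-2-methylhepta-2,6-dienal
Product: 11 (1S,4R,5S,6S)-5-(3-bromobut-3-en-1-yl)-4,6-dimethyl-3-oxo-2-oxabicyclo[2.2.2]oct-7-ene-6-carbaldehyde (endo-formyl adduct)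
Conditions: (S)-1-(2-methylphenyl)-3,3-diphenyltetrahydro-1H,3H-pyrrolo[1,2-c][1,3,2]oxazaborole (20 mol %), HN(SO2CF3)2 (18 mol %), 2 (1.5 equiv), CH2Cl2, −40 → 0 °C; adduct kept cold and taken directly into step 6
Reagents that add atoms: none
Why: Proposed new method: the boron-bound s-trans enal should react with the pyrone diene (C3=C4–C5=C6) in a normal-demand, asynchronous but concerted [4+2] cycloaddition whose leading bond joins pyrone C3, the carbon at which 2-pyrones accept electrophiles, to the enal β-carbon while the ring oxygen stabilises the developing charge at C6; the closest known reaction type is the thermal or base-promoted Diels–Alder addition of 3-bromo- and 3-hydroxy-2-pyrones to acrylic dienophiles, which has not been shown for a 3-alkylpyrone, a trisubstituted enal or a chiral Lewis acid. Ring A (C1, C2, C3, C4, C5, C10) is closed in this one intermolecular step as the boat-shaped carbocycle of the 2-oxabicyclo[2.2.2]octene by the bonds C4–C5 and C1–C10. C10 and C5 (6S and 5S in the name of 11) take their relative configuration from suprafacial addition to the (E) double bond, which puts C9 and C6 trans, and their absolute configuration from the (S)-oxazaborolidinium ion, whose C-phenyl group should cover one face of the formyl-bound enal so that the diene adds to the Re face of the α-carbon. C1 and C4 (1S, 4R) follow from the endo transition state, in which the activated formyl group lies under C4=C5 of the pyrone and the methyl group and the chain face the hydrogen-free O–C(=O) bridge, so that C20, C6 and the lactone bridge end on one face of ring A. The step needs regio-, endo and facial selectivity: the orientation (pyrone C6 to the enal α-carbon) should be secured by the absence of a lone-pair donor at C3, by oxocarbenium-type stabilisation at C6 and by the fact that the reverse orientation would have to join the two fully substituted carbons C3 and Cα, while endo and facial control rest on the catalyst. The 3-methyl group also crowds the carbonyl lone pair of the pyrone that a Lewis acid would use, which should leave the catalyst to the aldehyde.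

**Step 6**
Reactants: 11 the endo adduct
Product: 12 (1S,4R,5S,6S)-5-(3-bromobut-3-en-1-yl)-4,6-dimethyl-3-oxo-2-oxabicyclo[2.2.2]octane-6-carbaldehyde
Conditions: KO2CN=NCO2K (8 equiv), AcOH (16 equiv, slow addition), CH2Cl2, 0 °C → rt
Reagents that add atoms: none
Why: diimide reduction, a concerted syn hydrogen transfer that should take the strained cis-disubstituted bicyclic alkene well before the 2-bromo-1-alkene and leaves aldehyde, C–Br bond and all stereocentres untouched, after which the lactone can no longer lose CO2.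

**Step 7**
Reactants: 12 the saturated lactone aldehyde
Product: 13 (2E)-3-[(1S,4R,5S,6S)-5-(3-bromobut-3-en-1-yl)-4,6-dimethyl-3-oxo-2-oxabicyclo[2.2.2]octan-6-yl]-N-methoxy-N-methylprop-2-enamide
Conditions: (EtO)2P(O)CH2C(O)N(OMe)Me (1.5 equiv), NaH (1.4 equiv), THF, 0 °C → rt
Reagents that add atoms: diethyl {2-[methoxy(methyl)amino]-2-oxoethyl}phosphonate, CCOP(=O)(CC(=O)N(C)OC)OCC
Why: Horner–Wadsworth–Emmons olefination of the non-enolisable neopentyl aldehyde to the (E)-enamide (C9=C11), done before the bridge is opened so that no β-hydroxy aldehyde prone to retro-aldol cleavage is ever formed.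

**Step 8**
Reactants: 13 the lactone enamide
Product: 14 methyl (1R,2S,3S,4S)-2-(3-bromobut-3-en-1-yl)-4-hydroxy-3-{(1E)-3-[methoxy(methyl)amino]-3-oxoprop-1-en-1-yl}-1,3-dimethylcyclohexane-1-carboxylate
Conditions: NaOMe (0.2 equiv), MeOH, 0 °C → rt
Reagents that add atoms: methanol, CO
Why: methoxide-catalysed transesterification of the bridged lactone, driven by release of the boat strain, with acyl–oxygen cleavage so that C1 and C4 keep their configuration and the C1 alcohol and C19 methyl ester appear cis.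

**Step 9**
Reactants: 14 the hydroxy ester
Product: 15 methyl (1R,2S,3S,4S)-4-(acetyloxy)-2-(3-bromobut-3-en-1-yl)-3-{(1E)-3-[methoxy(methyl)amino]-3-oxoprop-1-en-1-yl}-1,3-dimethylcyclohexane-1-carboxylate
Conditions: Ac2O, DMAP (cat.), pyridine, CH2Cl2, rt
Reagents that add atoms: acetic anhydride, CC(=O)OC(C)=O
Why: DMAP-catalysed acylation of the equatorial secondary alcohol, which installs the final C1 acetate and blocks the hydroxyl before radical and carbonyl chemistry.

**Step 10**
Reactants: 15 the bromo-diene acetate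
Product: 16 methyl (1R,4S,4aS,5R,8aS)-4-(acetyloxy)-5-{2-[methoxy(methyl)amino]-2-oxoethyl}-1,4a-dimethyl-6-methylidenedecahydronaphthalene-1-carboxylate
Conditions: Bu3SnH (1.3 equiv), AIBN (0.2 equiv), benzene (0.005 M), 80 °C, slow addition
Reagents that add atoms: none
Why: tin hydride-mediated 6-exo-trig cyclisation of the C8 vinyl radical onto the β-carbon (C9) of the unsaturated amide, closing ring B with its exocyclic methylene through a chair-like transition state on the ring A chair in which C11 sits pseudo-equatorial and anti to C5, so that H9 should end axial on the face of H5 (9R).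

**Step 11**
Reactants: 16 the decalin amide
Product: 18 methyl (1R,4S,4aS,5R,8aS)-4-(acetyloxy)-1,4a-dimethyl-6-methylidene-5-(2-oxoethyl)decahydronaphthalene-1-carboxylate, via aluminium hemiaminal 17 (not isolated)
Conditions: iBu2AlH (1.2 equiv), THF, −78 °C; aq. KNaC4H4O6
Reagents that add atoms: none
Why: chemoselective partial reduction in which the electrophilic hydride should coordinate and reduce the more Lewis-basic N-methoxy-N-methylamide to a chelated hemiaminal stable at −78 °C, while the acetate and the hindered axial C19 ester react more slowly in THF.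

**Step 12**
Reactants: 18 the C12 aldehyde; 9 2-(triphenylphosphoranylidene)propanal
Product: 19 methyl (1R,4S,4aS,5R,8aS)-4-(acetyloxy)-1,4a-dimethyl-6-methylidene-5-[(2E)-3-methyl-4-oxobut-2-en-1-yl]decahydronaphthalene-1-carboxylate
Conditions: toluene, 80 °C
Reagents that add atoms: none
Why: Wittig olefination with the stabilised formyl ylide, which should give the (12E) trisubstituted C12=C13 enal.

**Step 13**
Reactants: 19 the (12E)-enal
Product: 20 methyl (1R,4S,4aS,5R,8aS)-4-(acetyloxy)-1,4a-dimethyl-6-methylidene-5-[(2E)-3-methylpenta-2,4-dien-1-yl]decahydronaphthalene-1-carboxylate (CNP0235031.1)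
Conditions: Ph3PCH3Br (1.3 equiv), KN(SiMe3)2 (1.2 equiv), THF, 0 °C; then 19, −78 → 0 °C
Reagents that add atoms: methyltriphenylphosphonium bromide, C[P+](c1ccccc1)(c1ccccc1)c1ccccc1.[Br-]
Why: Wittig methylenation of the aldehyde by 1,2-addition, which completes the C14=C15 vinyl group without touching the (12E) alkene and should outpace any attack on acetate or ester at low temperature.

**Compound list**
1 | 3-bromo-2H-pyran-2-one | O=C1OC=CC=C1Br | starting material
2 | 3-methyl-2H-pyran-2-one | CC1=CC=COC1=O | intermediate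
3 | tert-butyl acetate | CC(=O)OC(C)(C)C | starting material
4 | 2,3-dibromoprop-1-ene | C=C(Br)CBr | starting material
5 | lithium 1-tert-butoxyethen-1-olate | [Li]OC(=C)OC(C)(C)C | intermediate
6 | tert-butyl 4-bromopent-4-enoate | C=C(Br)CCC(=O)OC(C)(C)C | intermediate
7 | bis(2-methylpropyl)aluminium 4-bromo-1-tert-butoxypent-4-en-1-olate | C=C(Br)CCC(O[Al](CC(C)C)CC(C)C)OC(C)(C)C | intermediate
8 | 4-bromopent-4-enal | C=C(Br)CCC=O | intermediate
9 | 2-(triphenylphosphoranylidene)propanal | CC(C=O)=P(c1ccccc1)(c1ccccc1)c1ccccc1 | starting material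
10 | (2E)-6-bromo-2-methylhepta-2,6-dienal | O=C/C(C)=C/CCC(Br)=C | intermediate
11 | (1S,4R,5S,6S)-5-(3-bromobut-3-en-1-yl)-4,6-dimethyl-3-oxo-2-oxabicyclo[2.2.2]oct-7-ene-6-carbaldehyde | C=C(Br)CC[C@H]1[C@](C)(C=O)[C@H]2OC(=O)[C@]1(C)C=C2 | intermediate
12 | (1S,4R,5S,6S)-5-(3-bromobut-3-en-1-yl)-4,6-dimethyl-3-oxo-2-oxabicyclo[2.2.2]octane-6-carbaldehyde | C=C(Br)CC[C@H]1[C@](C)(C=O)[C@H]2OC(=O)[C@]1(C)CC2 | intermediate
13 | (2E)-3-[(1S,4R,5S,6S)-5-(3-bromobut-3-en-1-yl)-4,6-dimethyl-3-oxo-2-oxabicyclo[2.2.2]octan-6-yl]-N-methoxy-N-methylprop-2-enamide | C=C(Br)CC[C@H]1[C@](C)(/C=C/C(=O)N(C)OC)[C@H]2OC(=O)[C@]1(C)CC2 | intermediate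
14 | methyl (1R,2S,3S,4S)-2-(3-bromobut-3-en-1-yl)-4-hydroxy-3-{(1E)-3-[methoxy(methyl)amino]-3-oxoprop-1-en-1-yl}-1,3-dimethylcyclohexane-1-carboxylate | C=C(Br)CC[C@H]1[C@](C)(/C=C/C(=O)N(C)OC)[C@@H](O)CC[C@@]1(C)C(=O)OC | intermediate
15 | methyl (1R,2S,3S,4S)-4-(acetyloxy)-2-(3-bromobut-3-en-1-yl)-3-{(1E)-3-[methoxy(methyl)amino]-3-oxoprop-1-en-1-yl}-1,3-dimethylcyclohexane-1-carboxylate | C=C(Br)CC[C@H]1[C@](C)(/C=C/C(=O)N(C)OC)[C@@H](OC(C)=O)CC[C@@]1(C)C(=O)OC | intermediate
16 | methyl (1R,4S,4aS,5R,8aS)-4-(acetyloxy)-5-{2-[methoxy(methyl)amino]-2-oxoethyl}-1,4a-dimethyl-6-methylidenedecahydronaphthalene-1-carboxylate | CON(C)C(=O)C[C@@H]1C(=C)CC[C@H]2[C@@]1(C)[C@@H](OC(C)=O)CC[C@@]2(C)C(=O)OC | intermediate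
17 | methyl (1R,4S,4aS,5R,8aS)-4-(acetyloxy)-5-{2-[bis(2-methylpropyl)alumanyloxy]-2-[methoxy(methyl)amino]ethyl}-1,4a-dimethyl-6-methylidenedecahydronaphthalene-1-carboxylate | CON(C)C(O[Al](CC(C)C)CC(C)C)C[C@@H]1C(=C)CC[C@H]2[C@@]1(C)[C@@H](OC(C)=O)CC[C@@]2(C)C(=O)OC | intermediate
18 | methyl (1R,4S,4aS,5R,8aS)-4-(acetyloxy)-1,4a-dimethyl-6-methylidene-5-(2-oxoethyl)decahydronaphthalene-1-carboxylate | O=CC[C@@H]1C(=C)CC[C@H]2[C@@]1(C)[C@@H](OC(C)=O)CC[C@@]2(C)C(=O)OC | intermediate
19 | methyl (1R,4S,4aS,5R,8aS)-4-(acetyloxy)-1,4a-dimethyl-6-methylidene-5-[(2E)-3-methyl-4-oxobut-2-en-1-yl]decahydronaphthalene-1-carboxylate | O=C/C(C)=C/C[C@@H]1C(=C)CC[C@H]2[C@@]1(C)[C@@H](OC(C)=O)CC[C@@]2(C)C(=O)OC | intermediate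
20 | methyl (1R,4S,4aS,5R,8aS)-4-(acetyloxy)-1,4a-dimethyl-6-methylidene-5-[(2E)-3-methylpenta-2,4-dien-1-yl]decahydronaphthalene-1-carboxylate | C=C/C(C)=C/C[C@@H]1C(=C)CC[C@H]2[C@@]1(C)[C@@H](OC(C)=O)CC[C@@]2(C)C(=O)OC | target

**Step count**
Total: 13 steps. Longest linear sequence: 12 steps (steps 2–13, from tert-butyl acetate); the pyrone branch is one step.

**Steps most likely to fail**

1. Step 5. The pyrone and lactone carbonyls may hold the boron Lewis acid so that the enal is not turned over, and the trisubstituted enal may be attacked with poor facial or endo discrimination. The fallback sets out from 2 and 10 and comes back at 12. The two partners are combined without catalyst in CH2Cl2 at 12–15 kbar and room temperature, the known pressure-promoted Diels–Alder addition of 2-pyrones to α,β-unsaturated carbonyl dienophiles that keeps the CO2 bridge; orientation then rests on the steric matching alone. This should give 11 as a racemate, that is together with its enantiomer (1R,4S,5R,6R)-5-(3-bromobut-3-en-1-yl)-4,6-dimethyl-3-oxo-2-oxabicyclo[2.2.2]oct-7-ene-6-carbaldehyde F1. Diimide reduction as in step 6 gives 12 with (1R,4S,5R,6R)-5-(3-bromobut-3-en-1-yl)-4,6-dimethyl-3-oxo-2-oxabicyclo[2.2.2]octane-6-carbaldehyde F2. The enantiomers are separated at this thermally stable stage by preparative chromatography on a chiral stationary phase, and 12 goes on to step 7.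

2. Step 10. Facial control at C9 may be incomplete during the radical closure, with C11 entering axially. The fallback sets out from 16 as it leaves step 10 in admixture with its C9 epimer, methyl (1R,4S,4aS,5S,8aS)-4-(acetyloxy)-5-{2-[methoxy(methyl)amino]-2-oxoethyl}-1,4a-dimethyl-6-methylidenedecahydronaphthalene-1-carboxylate F3, and comes back at 16. It puts C9 under thermodynamic control. Ozonolysis of the mixture (O3, CH2Cl2/MeOH, −78 °C; Me2S) cleaves the exocyclic methylene to the C8 ketones methyl (1R,4S,4aR,5S,8aS)-4-(acetyloxy)-5-{2-[methoxy(methyl)amino]-2-oxoethyl}-1,4a-dimethyl-6-oxodecahydronaphthalene-1-carboxylate F4 and methyl (1R,4S,4aR,5R,8aS)-4-(acetyloxy)-5-{2-[methoxy(methyl)amino]-2-oxoethyl}-1,4a-dimethyl-6-oxodecahydronaphthalene-1-carboxylate F5. C9 is now α to a ketone, so DBU in toluene should equilibrate F5 through the enolate to F4, which carries C11 equatorial. Non-basic methylenation with Zn/CH2Br2/TiCl4, which does not disturb C9, returns 16 as a single epimer.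

3. Step 11. Hydride transfer to the C1 acetate may compete with reduction of the amide, with loss of the acetyl group. The fallback sets out from 14 and comes back at 20; it carries C1 as a silyl ether and acetylates last.
 - Et3SiOTf and 2,6-lutidine give methyl (1R,2S,3S,4S)-2-(3-bromobut-3-en-1-yl)-3-{(1E)-3-[methoxy(methyl)amino]-3-oxoprop-1-en-1-yl}-1,3-dimethyl-4-[(triethylsilyl)oxy]cyclohexane-1-carboxylate F6.
 - Radical closure as in step 10 gives methyl (1R,4S,4aS,5R,8aS)-5-{2-[methoxy(methyl)amino]-2-oxoethyl}-1,4a-dimethyl-6-methylidene-4-[(triethylsilyl)oxy]decahydronaphthalene-1-carboxylate F7.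
 - iBu2AlH at −78 °C, now with only the hindered C19 ester as competitor, gives methyl (1R,4S,4aS,5R,8aS)-1,4a-dimethyl-6-methylidene-5-(2-oxoethyl)-4-[(triethylsilyl)oxy]decahydronaphthalene-1-carboxylate F8.
 - Ylide 9 gives methyl (1R,4S,4aS,5R,8aS)-1,4a-dimethyl-6-methylidene-5-[(2E)-3-methyl-4-oxobut-2-en-1-yl]-4-[(triethylsilyl)oxy]decahydronaphthalene-1-carboxylate F9.
 - Methylenation as in step 13 gives methyl (1R,4S,4aS,5R,8aS)-1,4a-dimethyl-6-methylidene-5-[(2E)-3-methylpenta-2,4-dien-1-yl]-4-[(triethylsilyl)oxy]decahydronaphthalene-1-carboxylate F10.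
 - HF·pyridine in THF frees methyl (1R,4S,4aS,5R,8aS)-4-hydroxy-1,4a-dimethyl-6-methylidene-5-[(2E)-3-methylpenta-2,4-dien-1-yl]decahydronaphthalene-1-carboxylate F11, and Ac2O/DMAP/pyridine then gives 20.

**Further compounds**
F1 | step 5 | (1R,4S,5R,6R)-5-(3-bromobut-3-en-1-yl)-4,6-dimethyl-3-oxo-2-oxabicyclo[2.2.2]oct-7-ene-6-carbaldehyde | C=C(Br)CC[C@@H]1[C@@](C)(C=O)[C@@H]2OC(=O)[C@@]1(C)C=C2
F2 | step 5 | (1R,4S,5R,6R)-5-(3-bromobut-3-en-1-yl)-4,6-dimethyl-3-oxo-2-oxabicyclo[2.2.2]octane-6-carbaldehyde | C=C(Br)CC[C@@H]1[C@@](C)(C=O)[C@@H]2OC(=O)[C@@]1(C)CC2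
F3 | step 10 | methyl (1R,4S,4aS,5S,8aS)-4-(acetyloxy)-5-{2-[methoxy(methyl)amino]-2-oxoethyl}-1,4a-dimethyl-6-methylidenedecahydronaphthalene-1-carboxylate | CON(C)C(=O)C[C@H]1C(=C)CC[C@H]2[C@@]1(C)[C@@H](OC(C)=O)CC[C@@]2(C)C(=O)OC
F4 | step 10 | methyl (1R,4S,4aR,5S,8aS)-4-(acetyloxy)-5-{2-[methoxy(methyl)amino]-2-oxoethyl}-1,4a-dimethyl-6-oxodecahydronaphthalene-1-carboxylate | CON(C)C(=O)C[C@@H]1C(=O)CC[C@H]2[C@@]1(C)[C@@H](OC(C)=O)CC[C@@]2(C)C(=O)OC
F5 | step 10 | methyl (1R,4S,4aR,5R,8aS)-4-(acetyloxy)-5-{2-[methoxy(methyl)amino]-2-oxoethyl}-1,4a-dimethyl-6-oxodecahydronaphthalene-1-carboxylate | CON(C)C(=O)C[C@H]1C(=O)CC[C@H]2[C@@]1(C)[C@@H](OC(C)=O)CC[C@@]2(C)C(=O)OC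
F6 | step 11 | methyl (1R,2S,3S,4S)-2-(3-bromobut-3-en-1-yl)-3-{(1E)-3-[methoxy(methyl)amino]-3-oxoprop-1-en-1-yl}-1,3-dimethyl-4-[(triethylsilyl)oxy]cyclohexane-1-carboxylate | C=C(Br)CC[C@H]1[C@](C)(/C=C/C(=O)N(C)OC)[C@@H](O[Si](CC)(CC)CC)CC[C@@]1(C)C(=O)OC
F7 | step 11 | methyl (1R,4S,4aS,5R,8aS)-5-{2-[methoxy(methyl)amino]-2-oxoethyl}-1,4a-dimethyl-6-methylidene-4-[(triethylsilyl)oxy]decahydronaphthalene-1-carboxylate | CON(C)C(=O)C[C@@H]1C(=C)CC[C@H]2[C@@]1(C)[C@@H](O[Si](CC)(CC)CC)CC[C@@]2(C)C(=O)OC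
F8 | step 11 | methyl (1R,4S,4aS,5R,8aS)-1,4a-dimethyl-6-methylidene-5-(2-oxoethyl)-4-[(triethylsilyl)oxy]decahydronaphthalene-1-carboxylate | O=CC[C@@H]1C(=C)CC[C@H]2[C@@]1(C)[C@@H](O[Si](CC)(CC)CC)CC[C@@]2(C)C(=O)OC
F9 | step 11 | methyl (1R,4S,4aS,5R,8aS)-1,4a-dimethyl-6-methylidene-5-[(2E)-3-methyl-4-oxobut-2-en-1-yl]-4-[(triethylsilyl)oxy]decahydronaphthalene-1-carboxylate | O=C/C(C)=C/C[C@@H]1C(=C)CC[C@H]2[C@@]1(C)[C@@H](O[Si](CC)(CC)CC)CC[C@@]2(C)C(=O)OC
F10 | step 11 | methyl (1R,4S,4aS,5R,8aS)-1,4a-dimethyl-6-methylidene-5-[(2E)-3-methylpenta-2,4-dien-1-yl]-4-[(triethylsilyl)oxy]decahydronaphthalene-1-carboxylate | C=C/C(C)=C/C[C@@H]1C(=C)CC[C@H]2[C@@]1(C)[C@@H](O[Si](CC)(CC)CC)CC[C@@]2(C)C(=O)OC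
F11 | step 11 | methyl (1R,4S,4aS,5R,8aS)-4-hydroxy-1,4a-dimethyl-6-methylidene-5-[(2E)-3-methylpenta-2,4-dien-1-yl]decahydronaphthalene-1-carboxylate | C=C/C(C)=C/C[C@@H]1C(=C)CC[C@H]2[C@@]1(C)[C@@H](O)CC[C@@]2(C)C(=O)OC
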